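**Plan**

Rings are lettered A–E from the 2,4,6-trihydroxyphenyl end. Ring D carries the oxygen to ring C at D1, its only hydrogen at D2, hydroxyls at D3–D5 and the oxygen to ring E at D6.
Enabling feature: D3–D4–D5–D6 is a run of four oxygen-bearing carbons, which is a squaric acid core with ring E already on the D6 oxygen. D1–D2 is an O-substituted carbon beside a CH, which is the triple bond of a ring C aryl ethynyl ether.
Retrosynthetic cuts, in order: the fourteen O–CH3 bonds of a permethyl ether; the B6–O bond to ring C (Ullmann); the D2–D3 and D1–D6 bonds of ring D (cyclobutenone/alkyne benzannulation); the B1–O bond to ring A (Ullmann).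
Forward: squaric acid and the ring E phenol give a 2-aryloxy-3,4-dimethoxycyclobutenone, and the ring C quinone and trichloroethylene give the ynol ether. Heating the two creates ring D and the C–D–E trimer; the separately made A–B iodide is then attached to the ring C oxygen, and global demethylation follows.
Rings A, B, C and E are bought as arenes; ring D is the only ring that is built.
Stereochemistry: the target has no stereocentre. The one sp3 centre of the cyclobutenone is racemic and disappears on aromatisation.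

Key step: step 10

Remark: 2,4,6-trimethoxyphenol and 5-iodo-1,2,3-trimethoxybenzene are taken to be catalogue chemicals.

**Route**

Step 1
Reactants: 1 squaric acid
Product: 2 3,4-dichlorocyclobut-3-ene-1,2-dione
Conditions: (COCl)2 (2.2 equiv), DMF (cat.), ClCH2CH2Cl, 50 °C
Reagents that add atoms: oxalyl chloride, O=C(Cl)C(=O)Cl
Why: Vilsmeier-type chlorination of a vinylogous carboxylic acid, which is the standard preparation of squaric dichloride.

Step 2
Reactants: 2 3,4-dichlorocyclobut-3-ene-1,2-dione
Product: 3 3-chloro-4-methoxycyclobut-3-ene-1,2-dione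
Conditions: MeOH (1.0 equiv), CH2Cl2, −20 °C to rt
Reagents that add atoms: methanol, CO
Why: Addition–elimination at a vinylogous acid chloride; the methoxy group that enters donates into the enedione and slows the second exchange, so one equivalent of methanol should stop at the ester chloride.

Step 3
Reactants: 3 3-chloro-4-methoxycyclobut-3-ene-1,2-dione; 4 3,4,5-trimethoxyphenol
Product: 5 3-methoxy-4-(3,4,5-trimethoxyphenoxy)cyclobut-3-ene-1,2-dione
Conditions: Et3N (1.05 equiv), CH2Cl2, −78 to 0 °C
Reagents that add atoms: none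
Why: Addition–elimination (vinylogous acyl substitution) in which chloride is a far better leaving group than methoxide, so the phenol should replace only chlorine and attack through oxygen, making the crowded D6–O bond without an aryl C–O coupling.

Step 4
Reactants: 5 3-methoxy-4-(3,4,5-trimethoxyphenoxy)cyclobut-3-ene-1,2-dione
Product: 6 rac-4-hydroxy-3-methoxy-2-(3,4,5-trimethoxyphenoxy)cyclobut-2-en-1-one
Conditions: LiAlH(Ot-Bu)3 (1.1 equiv), THF, −78 °C; pH 7 buffer
Reagents that add atoms: none
Why: 1,2-Reduction of a squarate ester with a bulky aluminium hydride is the known route to 4-hydroxycyclobutenones; the carbonyl conjugated through the ring C=C with the weaker aryloxy donor, and flanked by the smaller methoxy group, is the more electrophilic and accessible one, and the new carbinol centre is racemic and is erased in step 10.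

Step 5
Reactants: 6 rac-4-hydroxy-3-methoxy-2-(3,4,5-trimethoxyphenoxy)cyclobut-2-en-1-one
Product: 7 rac-3,4-dimethoxy-2-(3,4,5-trimethoxyphenoxy)cyclobut-2-en-1-one
Conditions: MeI, Ag2O, 4 Å MS, MeCN, rt, dark
Reagents that add atoms: iodomethane, CI
Why: Purdie methylation works under nearly neutral conditions and is the established way to cap 4-hydroxycyclobutenones without base-induced ring opening or acid-induced collapse to a cyclobutenedione.

Step 6
Reactants: 8 2,6-dimethoxy-1,4-benzoquinone
Product: 9 2,6-dimethoxybenzene-1,4-diol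
Conditions: Na2S2O4, EtOAc/H2O, rt
Reagents that add atoms: none
Why: Dithionite reduction of a quinone to its hydroquinone, a routine two-electron reduction.

Step 7
Reactants: 9 2,6-dimethoxybenzene-1,4-diol
Product: 10 4-(benzyloxy)-2,6-dimethoxyphenol
Conditions: BnBr (1.0 equiv), K2CO3 (1.0 equiv), degassed acetone, rt to 50 °C, argon
Reagents that add atoms: benzyl bromide, BrCc1ccccc1
Why: Williamson ether synthesis; the hydroxyl flanked by two hydrogens is both more acidic and far less crowded than the one between the two methoxy groups, so it should be alkylated first.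

Step 8
Reactants: 10 4-(benzyloxy)-2,6-dimethoxyphenol; 11 trichloroethylene
Product: 13 5-(benzyloxy)-2-{[(E)-1,2-dichloroethenyl]oxy}-1,3-dimethoxybenzene, via dichloroacetylene 12 (not isolated)
Conditions: K2CO3, DMF, 70 °C
Reagents that add atoms: none
Why: Known O-dichlorovinylation of phenols: base removes HCl from trichloroethylene, the phenoxide adds anti to the small linear dichloroacetylene, and protonation gives the E ether, so the hindered D1–O bond forms without an aryl C–O coupling.

Step 9
Reactants: 13 5-(benzyloxy)-2-{[(E)-1,2-dichloroethenyl]oxy}-1,3-dimethoxybenzene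
Product: 16 5-(benzyloxy)-2-(ethynyloxy)-1,3-dimethoxybenzene, via chloroethynyl ether 14 (not isolated), via lithium acetylide 15 (not isolated)
Conditions: n-BuLi (2.3 equiv), Et2O, −78 to −40 °C; H2O, −78 °C
Reagents that add atoms: none
Why: Standard dichlorovinyl ether route to ynol ethers (β-elimination of HCl, chlorine–lithium exchange, protonation), run cold enough that the benzyl ether and the ring hydrogens are not metalated.

Step 10
Reactants: 7 rac-3,4-dimethoxy-2-(3,4,5-trimethoxyphenoxy)cyclobut-2-en-1-one; 16 5-(benzyloxy)-2-(ethynyloxy)-1,3-dimethoxybenzene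
Product: 21 5-[4-(benzyloxy)-2,6-dimethoxyphenoxy]-2,3-dimethoxy-4-(3,4,5-trimethoxyphenoxy)phenol, via vinylketene 17 (not isolated), via alkenylcyclobutenone 18 (not isolated), via dienylketene 19 (not isolated), via cyclohexadienone 20 (not isolated)
Conditions: 16 (1.5 equiv), toluene (0.1 M), 110 °C, argon
Reagents that add atoms: none
Why: Proposed new method: heat opens 7 by a conrotatory four-electron process in which the C4 methoxy group turns outward, and the ketene C=C of the resulting vinylketene 17 adds (2+2) to the polarised triple bond of 16, the nucleophilic CH terminus bonding to the ketene carbonyl carbon (D2–D3) and the oxygen-bearing alkyne carbon to the aryloxy-bearing carbon (D1–D6) to give 18. A second four-electron opening of 18, with the aryloxy group on the quaternary carbon turning outward and the alkenyl arm therefore inward, gives dienylketene 19, and ring D closes by a six-electron disrotatory electrocyclisation (ketene carbon onto the CH(OMe) terminus, D3–D4) to dienone 20, which enolises to phenol 21. The closest known chemistry is the Danheiser benzannulation of alkyl- or aryl-substituted cyclobutenones with alkoxy- and silyloxyacetylenes, together with the thermal opening of squarate-derived 4-oxygenated cyclobutenones used in the Moore rearrangement; untested is the bimolecular pairing of a 2,3,4-trioxygenated cyclobutenone with an aryl ethynyl ether. The one selectivity needed is the orientation of the (2+2) step, which the ynol ether polarisation secures, and it sets the D6 aryloxy group next to the D1 aryloxy group and the hydrogen at D2 because the ketone of 7 sits beside the aryloxy carbon. No stereocentre has to be controlled, since the racemic centres of 7, 18 and 20 all vanish on aromatisation. An aryl ethynyl ether has no β-hydrogen for retro-ene loss of the alkyne at this temperature, its two ortho methoxy groups shield it from self-addition, and its excess keeps the ketene from acylating the phenol formed.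

Step 11
Reactants: 21 5-[4-(benzyloxy)-2,6-dimethoxyphenoxy]-2,3-dimethoxy-4-(3,4,5-trimethoxyphenoxy)phenol
Product: 22 1-[4-(benzyloxy)-2,6-dimethoxyphenoxy]-3,4,5-trimethoxy-2-(3,4,5-trimethoxyphenoxy)benzene
Conditions: MeI, K2CO3, acetone, 50 °C
Reagents that add atoms: iodomethane, CI
Why: Williamson methylation caps the D3 hydroxyl, so that the later coupling meets only one free phenol.

Step 12
Reactants: 22 1-[4-(benzyloxy)-2,6-dimethoxyphenoxy]-3,4,5-trimethoxy-2-(3,4,5-trimethoxyphenoxy)benzene
Product: 23 3,5-dimethoxy-4-[3,4,5-trimethoxy-2-(3,4,5-trimethoxyphenoxy)phenoxy]phenol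
Conditions: H2 (1 atm), 10% Pd/C, EtOAc/MeOH, rt
Reagents that add atoms: none
Why: Catalytic hydrogenolysis cleaves only the benzylic C–O bond; methyl aryl and diaryl ethers are inert under these conditions.

Step 13
Reactants: 24 5-iodo-1,2,3-trimethoxybenzene
Product: 25 2-bromo-1-iodo-3,4,5-trimethoxybenzene
Conditions: NBS (1.0 equiv), MeCN, 0 °C to rt
Reagents that add atoms: N-bromosuccinimide, O=C1CCC(=O)N1Br
Why: Electrophilic aromatic bromination; the two open positions of 24 are equivalent and each lies ortho and para to a methoxy group, so a single monobromide should form, and the halogen that marks B6 is in place before the still more activated ring A enters.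

Step 14
Reactants: 25 2-bromo-1-iodo-3,4,5-trimethoxybenzene; 26 2,4,6-trimethoxyphenol
Product: 27 2-bromo-3,4,5-trimethoxy-1-(2,4,6-trimethoxyphenoxy)benzene
Conditions: CuI (10 mol %), picolinic acid (20 mol %), K3PO4, DMSO, 90 °C, argon
Reagents that add atoms: none
Why: Ullmann-type diaryl ether synthesis with a catalyst system known to accept 2,6-disubstituted phenols and ortho-substituted aryl iodides; the weaker and less crowded C–I bond should react while the C–Br bond, flanked on both sides, stays.

Step 15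
Reactants: 27 2-bromo-3,4,5-trimethoxy-1-(2,4,6-trimethoxyphenoxy)benzene
Product: 29 2-iodo-3,4,5-trimethoxy-1-(2,4,6-trimethoxyphenoxy)benzene, via aryllithium 28 (not isolated)
Conditions: n-BuLi (1.05 equiv), THF, −78 °C; I2, −78 °C
Reagents that add atoms: iodine, II
Why: Bromine–lithium exchange followed by iodine quench; at −78 °C the exchange is far faster than ortho-lithiation of ring A, so iodine should end up only at B6.

Step 16
Reactants: 23 3,5-dimethoxy-4-[3,4,5-trimethoxy-2-(3,4,5-trimethoxyphenoxy)phenoxy]phenol; 29 2-iodo-3,4,5-trimethoxy-1-(2,4,6-trimethoxyphenoxy)benzene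
Product: 30 tetradeca-O-methyl ether of the target (rings A–E joined)
Conditions: 29 (1.5 equiv), CuI (20 mol %), picolinic acid (40 mol %), K3PO4, DMSO, 100 °C, argon
Reagents that add atoms: none
Why: Ullmann-type diaryl ether synthesis; phenol 23 has two free ortho positions, so crowding is confined to the iodide partner, and coupling of 2,6-dioxygenated aryl halides with unhindered phenols is the classical entry to polymethoxylated oligo(phenyl ethers).

Step 17
Reactants: 30 tetradeca-O-methyl ether of the target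
Product: 31 5-{2,6-dihydroxy-4-[2,3,4-trihydroxy-6-(2,4,6-trihydroxyphenoxy)phenoxy]phenoxy}-4-(3,4,5-trihydroxyphenoxy)benzene-1,2,3-triol (CNP0273977.0)
Conditions: BBr3 (30 equiv), CH2Cl2, −78 °C to rt; degassed H2O, 0 °C, argon
Reagents that add atoms: none
Why: Lewis-acid cleavage of aryl methyl ethers, in which bromide attacks the methyl carbon of the boron-complexed ether; the four diaryl ether bonds offer no sp3 carbon and should persist, and oxygen is excluded at work-up because the pyrogallol rings oxidise readily.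

**Compound list**

1 | squaric acid | O=C1C(O)=C(O)C1=O | starting material
2 | 3,4-dichlorocyclobut-3-ene-1,2-dione | O=C1C(Cl)=C(Cl)C1=O | intermediate
3 | 3-chloro-4-methoxycyclobut-3-ene-1,2-dione | COC1=C(Cl)C(=O)C1=O | intermediate
4 | 3,4,5-trimethoxyphenol | COc1cc(O)cc(OC)c1OC | starting material
5 | 3-methoxy-4-(3,4,5-trimethoxyphenoxy)cyclobut-3-ene-1,2-dione | COC1=C(Oc2cc(OC)c(OC)c(OC)c2)C(=O)C1=O | intermediate
6 | rac-4-hydroxy-3-methoxy-2-(3,4,5-trimethoxyphenoxy)cyclobut-2-en-1-one | COC1=C(Oc2cc(OC)c(OC)c(OC)c2)C(=O)C1O | intermediate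
7 | rac-3,4-dimethoxy-2-(3,4,5-trimethoxyphenoxy)cyclobut-2-en-1-one | COC1C(=O)C(Oc2cc(OC)c(OC)c(OC)c2)=C1OC | intermediate
8 | 2,6-dimethoxy-1,4-benzoquinone | COC1=CC(=O)C=C(OC)C1=O | starting material
9 | 2,6-dimethoxybenzene-1,4-diol | COc1cc(O)cc(OC)c1O | intermediate
10 | 4-(benzyloxy)-2,6-dimethoxyphenol | COc1cc(OCc2ccccc2)cc(OC)c1O | intermediate
11 | trichloroethylene | ClC=C(Cl)Cl | starting material
12 | dichloroacetylene | ClC#CCl | intermediate
13 | 5-(benzyloxy)-2-{[(E)-1,2-dichloroethenyl]oxy}-1,3-dimethoxybenzene | COc1cc(OCc2ccccc2)cc(OC)c1O/C(Cl)=C\Cl | intermediate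
14 | 5-(benzyloxy)-2-[(chloroethynyl)oxy]-1,3-dimethoxybenzene | COc1cc(OCc2ccccc2)cc(OC)c1OC#CCl | intermediate
15 | {[4-(benzyloxy)-2,6-dimethoxyphenoxy]ethynyl}lithium | COc1cc(OCc2ccccc2)cc(OC)c1OC#C[Li] | intermediate
16 | 5-(benzyloxy)-2-(ethynyloxy)-1,3-dimethoxybenzene | COc1cc(OCc2ccccc2)cc(OC)c1OC#C | intermediate
17 | (3Z)-3,4-dimethoxy-2-(3,4,5-trimethoxyphenoxy)buta-1,3-dien-1-one (vinylketene) | O=C=C(Oc1cc(OC)c(OC)c(OC)c1)/C(OC)=C/OC | intermediate
18 | rac-3-[4-(benzyloxy)-2,6-dimethoxyphenoxy]-4-[(Z)-1,2-dimethoxyethenyl]-4-(3,4,5-trimethoxyphenoxy)cyclobut-2-en-1-one (alkenylcyclobutenone) | O=C1C=C(Oc2c(OC)cc(OCc3ccccc3)cc2OC)C1(Oc2cc(OC)c(OC)c(OC)c2)/C(OC)=C/OC | intermediate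
19 | (3Z,5Z)-3-[4-(benzyloxy)-2,6-dimethoxyphenoxy]-5,6-dimethoxy-4-(3,4,5-trimethoxyphenoxy)hexa-1,3,5-trien-1-one (dienylketene) | O=C=C/C(Oc1c(OC)cc(OCc2ccccc2)cc1OC)=C(Oc1cc(OC)c(OC)c(OC)c1)\C(OC)=C\OC | intermediate
20 | rac-3-[4-(benzyloxy)-2,6-dimethoxyphenoxy]-5,6-dimethoxy-4-(3,4,5-trimethoxyphenoxy)cyclohexa-2,4-dien-1-one (cyclohexadienone) | O=C1C=C(Oc2c(OC)cc(OCc3ccccc3)cc2OC)C(Oc2cc(OC)c(OC)c(OC)c2)=C(OC)C1OC | intermediate
21 | 5-[4-(benzyloxy)-2,6-dimethoxyphenoxy]-2,3-dimethoxy-4-(3,4,5-trimethoxyphenoxy)phenol | COc1cc(OCc2ccccc2)cc(OC)c1Oc1cc(O)c(OC)c(OC)c1Oc1cc(OC)c(OC)c(OC)c1 | intermediate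
22 | 1-[4-(benzyloxy)-2,6-dimethoxyphenoxy]-3,4,5-trimethoxy-2-(3,4,5-trimethoxyphenoxy)benzene | COc1cc(OCc2ccccc2)cc(OC)c1Oc1cc(OC)c(OC)c(OC)c1Oc1cc(OC)c(OC)c(OC)c1 | intermediate
23 | 3,5-dimethoxy-4-[3,4,5-trimethoxy-2-(3,4,5-trimethoxyphenoxy)phenoxy]phenol | COc1cc(O)cc(OC)c1Oc1cc(OC)c(OC)c(OC)c1Oc1cc(OC)c(OC)c(OC)c1 | intermediate
24 | 5-iodo-1,2,3-trimethoxybenzene | COc1cc(I)cc(OC)c1OC | starting material
25 | 2-bromo-1-iodo-3,4,5-trimethoxybenzene | COc1cc(I)c(Br)c(OC)c1OC | intermediate
26 | 2,4,6-trimethoxyphenol | COc1cc(OC)c(O)c(OC)c1 | starting material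
27 | 2-bromo-3,4,5-trimethoxy-1-(2,4,6-trimethoxyphenoxy)benzene | COc1cc(OC)c(Oc2cc(OC)c(OC)c(OC)c2Br)c(OC)c1 | intermediate
28 | [2,3,4-trimethoxy-6-(2,4,6-trimethoxyphenoxy)phenyl]lithium | COc1cc(OC)c(Oc2cc(OC)c(OC)c(OC)c2[Li])c(OC)c1 | intermediate
29 | 2-iodo-3,4,5-trimethoxy-1-(2,4,6-trimethoxyphenoxy)benzene | COc1cc(OC)c(Oc2cc(OC)c(OC)c(OC)c2I)c(OC)c1 | intermediate
30 | tetradeca-O-methyl ether of the target | COc1cc(OC)c(Oc2cc(OC)c(OC)c(OC)c2Oc2cc(OC)c(Oc3cc(OC)c(OC)c(OC)c3Oc3cc(OC)c(OC)c(OC)c3)c(OC)c2)c(OC)c1 | intermediate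
31 | 5-{2,6-dihydroxy-4-[2,3,4-trihydroxy-6-(2,4,6-trihydroxyphenoxy)phenoxy]phenoxy}-4-(3,4,5-trihydroxyphenoxy)benzene-1,2,3-triol (CNP0273977.0) | Oc1cc(O)c(Oc2cc(O)c(O)c(O)c2Oc2cc(O)c(Oc3cc(O)c(O)c(O)c3Oc3cc(O)c(O)c(O)c3)c(O)c2)c(O)c1 | target

**Counts**

Total step count: 17.
Longest linear sequence: 10 steps (steps 1–5, 10–12, 16 and 17, from squaric acid).

**Steps most likely to fail**

**Step 10 (Proposed new method).**
- What may go wrong: the electron-rich vinylketene may re-close or oligomerise faster than it is intercepted. The ynol ether may polymerise at the temperature that ring opening needs. The phenol formed may be acylated by remaining ketene.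
- Fallback (known chemistry only): ring D is taken from an arene, and both of its ether bonds are made by Ullmann couplings. The fallback sets out from 10 and 25.
- Under the conditions of step 14, the hindered phenol should couple at the C–I bond to give 2-bromo-1-[4-(benzyloxy)-2,6-dimethoxyphenoxy]-3,4,5-trimethoxybenzene F1.
- Bromine–lithium exchange with n-BuLi at −78 °C and an iodine quench should give 1-[4-(benzyloxy)-2,6-dimethoxyphenoxy]-2-iodo-3,4,5-trimethoxybenzene F2.
- A second CuI/picolinic acid coupling of F2 with the unhindered phenol 4, under the conditions of step 16, comes back to the route at 22.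

**Step 16.**
- What may go wrong: insertion of monovalent copper into the C–I bond of 29, which is electron-rich and flanked on both sides, may be too slow. Hydrodeiodination and oxidation of the phenol would then take over.
- Fallback: no aryl C–O coupling is used at B6. Ring B has the same substitution pattern as ring D, so it is grown on the ring C oxygen by the annulation that step 10 will by then have validated. The fallback sets out from 23 and 3.
- Et3N in CH2Cl2 should give the mixed squarate 3-methoxy-4-{3,5-dimethoxy-4-[3,4,5-trimethoxy-2-(3,4,5-trimethoxyphenoxy)phenoxy]phenoxy}cyclobut-3-ene-1,2-dione F3.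
- LiAlH(Ot-Bu)3 should then give the corresponding rac-4-hydroxy-3-methoxy-2-aryloxycyclobut-2-en-1-one F4, and MeI/Ag2O the rac-3,4-dimethoxy-2-aryloxycyclobut-2-en-1-one F5.
- In parallel, 26 and 11 with K2CO3 in DMF should give 2-{[(E)-1,2-dichloroethenyl]oxy}-1,3,5-trimethoxybenzene F6. n-BuLi followed by water should convert it into 2-(ethynyloxy)-1,3,5-trimethoxybenzene F7.
- Heating F5 and F7 in toluene should close ring B and give the pentamer with a free B3 hydroxyl, 4-{3,5-dimethoxy-4-[3,4,5-trimethoxy-2-(3,4,5-trimethoxyphenoxy)phenoxy]phenoxy}-2,3-dimethoxy-5-(2,4,6-trimethoxyphenoxy)phenol F8.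
- F8 is treated with BBr3 as in step 17 and comes back to the route at 31.

**Step 4.**
- What may go wrong: hydride may be delivered to the wrong carbonyl, because site selectivity between two electronically similar vinylogous esters could be poor.
- Fallback: the selectivity question is removed by symmetry, and the methoxy group is installed afterwards at the only position that can exchange. The fallback sets out from 2 and 4.
- Two equivalents of 4 with Et3N in CH2Cl2 should give 3,4-bis(3,4,5-trimethoxyphenoxy)cyclobut-3-ene-1,2-dione F9, whose two carbonyls are equivalent.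
- LiAlH(Ot-Bu)3 should give rac-4-hydroxy-2,3-bis(3,4,5-trimethoxyphenoxy)cyclobut-2-en-1-one F10, and MeI/Ag2O should give rac-4-methoxy-2,3-bis(3,4,5-trimethoxyphenoxy)cyclobut-2-en-1-one F11.
- Methanol with catalytic Et3N at 0 °C should then replace only the aryloxy group on the β-carbon of the enone by addition–elimination. The aryloxy group on the α-carbon cannot be attacked in this way. This comes back to the route at 7.

**Further compounds**

F1 | step 10 | 2-bromo-1-[4-(benzyloxy)-2,6-dimethoxyphenoxy]-3,4,5-trimethoxybenzene | COc1cc(OCc2ccccc2)cc(OC)c1Oc1cc(OC)c(OC)c(OC)c1Br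
F2 | step 10 | 1-[4-(benzyloxy)-2,6-dimethoxyphenoxy]-2-iodo-3,4,5-trimethoxybenzene | COc1cc(OCc2ccccc2)cc(OC)c1Oc1cc(OC)c(OC)c(OC)c1I
F3 | step 16 | 3-methoxy-4-{3,5-dimethoxy-4-[3,4,5-trimethoxy-2-(3,4,5-trimethoxyphenoxy)phenoxy]phenoxy}cyclobut-3-ene-1,2-dione | COC1=C(Oc2cc(OC)c(Oc3cc(OC)c(OC)c(OC)c3Oc3cc(OC)c(OC)c(OC)c3)c(OC)c2)C(=O)C1=O
F4 | step 16 | rac-4-hydroxy-3-methoxy-2-{3,5-dimethoxy-4-[3,4,5-trimethoxy-2-(3,4,5-trimethoxyphenoxy)phenoxy]phenoxy}cyclobut-2-en-1-one | COC1=C(Oc2cc(OC)c(Oc3cc(OC)c(OC)c(OC)c3Oc3cc(OC)c(OC)c(OC)c3)c(OC)c2)C(=O)C1O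
F5 | step 16 | rac-3,4-dimethoxy-2-{3,5-dimethoxy-4-[3,4,5-trimethoxy-2-(3,4,5-trimethoxyphenoxy)phenoxy]phenoxy}cyclobut-2-en-1-one | COC1C(=O)C(Oc2cc(OC)c(Oc3cc(OC)c(OC)c(OC)c3Oc3cc(OC)c(OC)c(OC)c3)c(OC)c2)=C1OC
F6 | step 16 | 2-{[(E)-1,2-dichloroethenyl]oxy}-1,3,5-trimethoxybenzene | COc1cc(OC)c(O/C(Cl)=C\Cl)c(OC)c1
F7 | step 16 | 2-(ethynyloxy)-1,3,5-trimethoxybenzene | COc1cc(OC)c(OC#C)c(OC)c1
F8 | step 16 | 4-{3,5-dimethoxy-4-[3,4,5-trimethoxy-2-(3,4,5-trimethoxyphenoxy)phenoxy]phenoxy}-2,3-dimethoxy-5-(2,4,6-trimethoxyphenoxy)phenol | COc1cc(OC)c(Oc2cc(O)c(OC)c(OC)c2Oc2cc(OC)c(Oc3cc(OC)c(OC)c(OC)c3Oc3cc(OC)c(OC)c(OC)c3)c(OC)c2)c(OC)c1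
F9 | step 4 | 3,4-bis(3,4,5-trimethoxyphenoxy)cyclobut-3-ene-1,2-dione | O=C1C(=O)C(Oc2cc(OC)c(OC)c(OC)c2)=C1Oc1cc(OC)c(OC)c(OC)c1
F10 | step 4 | rac-4-hydroxy-2,3-bis(3,4,5-trimethoxyphenoxy)cyclobut-2-en-1-one | O=C1C(O)C(Oc2cc(OC)c(OC)c(OC)c2)=C1Oc1cc(OC)c(OC)c(OC)c1
F11 | step 4 | rac-4-methoxy-2,3-bis(3,4,5-trimethoxyphenoxy)cyclobut-2-en-1-one | O=C1C(OC)C(Oc2cc(OC)c(OC)c(OC)c2)=C1Oc1cc(OC)c(OC)c(OC)c1
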